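(Readings and results were computed for substances that don't exist.)

I decided to count turnovers instead of solving a rate law for each flask.

| setting | ochre | blue | eta | delta |
|---|---|---|---|---|
| first end groups | 0.013 M | 0.030 M | 0.020 M | 0.020 M |
| second end groups | 0.020 M | 0.020 M | 0.0200 M | 0.0200 M |
| protic impurity | 1 mM | 1 mM | 1.00 mM | 1.00 mM |
| remark | run made earlier | run made earlier |  |  |
| time |  |  | 80 min | 40 min |

- ochre (time / min: links / %, first end groups / %): 25.0: 44.6, 49.1; 50.0: 62.9, 28.9; 80.0: 73.9, 19.7; 90.0: 75.9, 16.8
- blue (time / min: links / %, first end groups / %): 25.0: 37.9, 57.7; 50.0: 49.4, 46.8; 80.0: 55.6, 41.4; 90.0: 56.9, 39.1

(standard deviation of a reading: 0.5 percentage points)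

- which of the two ends with the longer chains by the average number of monomer units in a chain (unreacted monomers counted as chains of one) ("neither" if they lie within 10%) (eta / delta / neither)
- average number of monomer units in a chain (unreacted monomers counted as chains of one) at the end, eta
- average number of monomer units in a chain (unreacted monomers counted as chains of one) at the end, delta

At the last reading, links plus first end groups fell short of the charge by 0.949 mM in ochre and 1.20 mM in blue, close to the impurity charged. I therefore took that much of the first end groups as dead: they still end chains, but they cannot link.

For ochre, I took the logarithm of the fraction of second end groups left over the fraction of linkable first end groups left. Dividing by the gap between the two charges and by the time gave a rate constant, read from that last scattered reading, of 1.44 M⁻¹ min⁻¹.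

Multiplying it by the linkable first end groups and the time gave 2.18 for eta and 1.09 for delta. This is the count of turnovers. With nearly equal ends, the ends left fall to one part in one plus this count, so I expected chain lengths of 3.18 for eta and 2.09 for delta.

The forecast gave 3 for eta and 2.1 for delta, with eta longer, and of the sagging rate constant it said “the data can't separate these”.

The flasks gave 3.04 for eta and 2.12 for delta, so eta ended longer; my count ran higher than eta's result and close to delta's.

    first end groups + second end groups ⇌ links + released group (K = 31.0, k = 0.0260 M⁻¹ s⁻¹)
    first end groups + protic impurity → quenched substrate (k = 0.230 M⁻¹ s⁻¹)
    second end groups → decomposed reagent (k = 1.10 × 10⁻⁵ s⁻¹)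

The neighbouring flask was eta with 0.050 M of first end groups, so its ends were unequal and second end groups were the limiting reagent. Its turnovers came to 5.63, more than eta's 2.18. But one plus the count, 6.63, was not the length in this flask: with every second end group charged turned into links, the length would be 2.33. The neighbouring flask kept 3.20% of its second end groups and reached a length of 2.21.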